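A small charge of enzyme, 5.3 µM, is set against 10 mM of substrate, and the enzyme also destroys itself in pairs, a second-order loss.

substrate 10 mM; enzyme 5.3 µM

    substrate + enzyme → product + enzyme, rate k1*[substrate]*[enzyme]/(1 + ([substrate]/Km1)) (Km1 = 1.5 mM, k1 = 500 /M/s)
    2 enzyme → spent catalyst (k2 = 130 /M/s)

- two of one species on the left: rate k times its square, two consumed each time
- a form made of two catalysts counts as two
- charge of substrate (flask): 10 mM

- the form that holds most of the catalyst when 20% of the substrate are converted (enzyme / spent catalyst)
- its share of the catalyst then
- factor on the rate of making product when 20% of the substrate are converted if enzyme is charged twice over
- factor on the rate when 20% of the substrate are converted if enzyme is charged at 50 µM instead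

Take logarithms first. The natural logarithm of the enzyme concentration falls at a pace proportional to the enzyme concentration. A measure of progress on the substrate, W, rises at a pace proportional to the same enzyme concentration: W is the natural logarithm of charged over remaining substrate, plus the substrate converted divided by Km. Dividing one pace by the other removes both the enzyme concentration and the time. The natural logarithm of charged over remaining enzyme is therefore w times W, where w is the wear ratio, twice the rate constant of the loss over that of conversion, here 0.520.

At 20% conversion, W is 1.56, so the product wW is 0.809 and the enzyme keeps 44.5% of the catalyst. Spent catalyst, counted as two per form, holds 55.5%, which is more than the enzyme holds.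

The neighbouring flask, with twice the enzyme, looks nearly the same, and neither w nor W contains the enzyme charge. At 20% conversion it therefore stands at the same share and the same substrate, with double the enzyme concentration, so its rate comes out at a factor 2. A flask charged at 50 µM comes out at 9.43.

The forecast names spent catalyst at 55.5% with factors 2 and 9.43, arguing that “At fixed conversion the rate therefore scales directly” with the charge. The simulation gives spent catalyst at 55.5%, with factors 2.00 and 9.43.

In this flask at 4.00 h, with substrate at 30.3% of its charge, the wear ratio puts the enzyme at 4.80%, and the state there reads 4.80%. A second flask, the same but without the step to spent catalyst, has no wear and keeps its enzyme whole at 20% conversion, so the ratio expects 2.25 times this flask's rate. Run that way, with the step removed, the flask at 20% conversion makes product at 2.25 times this flask's rate.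

The numbers were chosen freely.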